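(The readings are simulated with constants of no real substance; the scatter is artificial.)

- From 3.00 h to 8.00 h no reading of delta or theta moves by more than 4 percentage points, against a scatter of 2 points, so we read each end as an equilibrium.

| setting | delta | theta | flask |
|---|---|---|---|
| starting material | 25 mM | 40 mM | 18 mM |
| second substrate | 36 mM | 36 mM | 36.0 mM |
| enzyme | 1.8 µM | 1.8 µM | 1.8 µM |
| remark | run made earlier | run made earlier |  |

- delta (time / h: target / %, starting material / %): 0.667: 50, 49; 1.00: 62, 37; 2.00: 73, 23; 3.00: 76, 23; 5.00: 77, 25; 8.00: 80, 26
- theta (time / h: target / %, starting material / %): 0.667: 34, 63; 1.00: 51, 51; 2.00: 64, 38; 3.00: 62, 35; 5.00: 63, 35; 8.00: 63, 38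

(scatter of a reading: 2 percentage points)

- the analysis behind the earlier runs scatters by 2 percentage points, standard deviation
- no earlier run changes the charge of enzyme; that part of a forecast is a guess
- no earlier run changes the charge of second substrate; that part of a forecast is a guess

1. apparent order in enzyme when 50% of the starting material are converted (percent change of the rate of making target for one percent more enzyme charged)
2. apparent order in second substrate when 50% of the starting material are converted (percent change of the rate of making target for one percent more second substrate charged)

- We count one starting material and one second substrate spent per target. Then [target]/([starting material][second substrate]) reads 0.192 mM⁻¹ in delta and 0.154 mM⁻¹ in theta, and we take the mean, 0.173 mM⁻¹.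
- Our number is the back-pull, the reverse rate as a fraction of the forward rate at 50% conversion in the flask: 0.214.
- We take the net rate to carry the factor one minus the back-pull, and at fixed conversion more [second substrate] shrinks the back-pull.
- In the flask a fixed amount of second substrate is spent by then, so one percent more charged is 1.33 percent more present.
- The back-pull term therefore gives the flask an estimated order of 0.363.
- One number is not enough: no run varies second substrate, so we guess 0.5 for the order at fixed back-pull, and our total is 1.03. For enzyme we guess 1.
- The forecast, on plateaus that “look like an equilibrium, not dead enzyme”, gives 1 in enzyme, as we do, and 0.9 in second substrate, less than our figure.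
- The flask gives 0.83 in enzyme and 0.83 in second substrate.

    starting material + enzyme ⇌ starting complex (K = 93.0 M⁻¹, k = 1880 M⁻¹ s⁻¹)
    second substrate + starting complex ⇌ ternary complex (K = 54.0 M⁻¹, k = 2240 M⁻¹ s⁻¹)
    ternary complex ⇌ enzyme + target (K = 0.0362 M, k = 12.4 s⁻¹)
    2 ternary complex ⇌ resting dimer, settled at all times (K = 9.65 × 10⁵ M⁻¹)

- With the back-pull at 0.214, our term of 0.363 falls short of the flask's order 0.83 in second substrate by 0.467. The back reaction of ternary complex to second substrate + starting complex is a part of the reason for that order, not the whole: in a run of the flask without it, the order falls from 0.83 to 0.17.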